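The route rests on disconnecting the lower pyran ring (ring F; primed locants denote the lower flavan unit) at C4'–C4a' and O1'–C2'. The key step makes both bonds in one operation by a formal [3+3] annulation: C4 of 2-bromoresorcinol adds to the β-carbon of an aryl vinyl ketone, released in situ from a ketonic Mannich salt, and the neighbouring hydroxyl condenses with the carbonyl, giving an achiral 8-bromoflav-2-ene. It exploits the resorcinol pattern of ring D: C8', which carries the interflavan bond, lies between O1' and the C7' oxygen, so both C–H/OH pairs of 2-bromoresorcinol are equivalent and bromine marks C8' for lithiation. Addition to an (S)-flavanone, dehydration and a double hydroboration then complete the five stereocentres.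

Key step: step 2

Locants: the upper unit has plain locants and rings A (benzo), B (catechol), C (pyran); the lower unit has primed locants and rings D (benzo), E (catechol), F (pyran). Fragments 7, 8 and 13 are named as chromenes with plain locants; their C8 becomes C8'.

Remark: the absolute sense of the PyOx ligand (step 5) and of IpcBH2 (step 7) is assigned by analogy with cyclic enones and 1-arylcycloalkenes; should either prove opposite, the antipodal reagent is used.

Step 1
Reactants: 1 1-[3,4-bis(benzyloxy)phenyl]ethan-1-one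
Product: 2 3-(dimethylamino)-1-[3,4-bis(benzyloxy)phenyl]propan-1-one hydrochloride
Conditions: (CH2O)n, Me2NH·HCl, HCl (cat.), EtOH, reflux
Reagents that add atoms: paraformaldehyde (as formaldehyde) C=O; dimethylamine hydrochloride C[NH2+]C.[Cl-]
Why: Mannich reaction of the methyl ketone enol with the iminium ion formed from formaldehyde and dimethylamine gives the crystalline β-aminoketone salt, a storable precursor of the vinyl ketone; no stereocentre is involved.

Step 2
Reactants: 2 3-(dimethylamino)-1-[3,4-bis(benzyloxy)phenyl]propan-1-one hydrochloride; 3 2-bromobenzene-1,3-diol (2-bromoresorcinol)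
Product: 7 8-bromo-2-[3,4-bis(benzyloxy)phenyl]-4H-chromen-7-ol, via enone 4 (not isolated), via keto-phenol 5 (not isolated), via hemiketal 6 (not isolated)
Conditions: 3 (3 equiv), TsOH·H2O (0.2 equiv), 1,4-dioxane, 4 Å MS, 95 °C
Reagents that add atoms: none
Why: Heating 2 releases enone 4 (retro-Michael loss of dimethylammonium chloride), and acid-catalysed Friedel–Crafts conjugate addition of C4 of 3 (para to one hydroxyl, ortho to the other) to its β-carbon forms the future C4'–C4a' bond (keto-phenol 5); the flanking hydroxyl then adds to the carbonyl (hemiketal 6) and loss of water forms the O1'–C2' enol ether. The closest known reaction type is the condensation of phenols and naphthols with vinyl ketones or ketonic Mannich bases to 4H-chromenes, a formal [3+3] annulation. Ring F closes by 6-exo-trig attack of the phenolic oxygen on the ketone followed by dehydration into the ring. No stereocentre is created: C2' and C3' are deliberately left as an enol ether so that both are set together later by one cis-hydroboration. The step needs C- over O-alkylation, one regiochemistry and a single annulation: O-addition to the enone is reversible while C-addition is not, the C2v symmetry of 3 makes its two C–H/OH pairs identical with bromine blocking the carbon between the oxygens, and a threefold excess of 3 (recovered) suppresses a second annulation on the product.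

Step 3
Reactants: 7 8-bromo-2-[3,4-bis(benzyloxy)phenyl]-4H-chromen-7-ol
Product: 8 7-(benzyloxy)-8-bromo-2-[3,4-bis(benzyloxy)phenyl]-4H-chromene
Conditions: BnBr, K2CO3, DMF, rt
Reagents that add atoms: benzyl bromide BrCc1ccccc1
Why: Williamson etherification of the phenoxide; the enol ether and the aryl bromide are inert to K2CO3 and no stereocentre is involved.

Step 4
Reactants: 9 7-hydroxy-4H-chromen-4-one
Product: 10 7-(benzyloxy)-4H-chromen-4-one
Conditions: BnBr, K2CO3, acetone, reflux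
Reagents that add atoms: benzyl bromide BrCc1ccccc1
Why: Williamson etherification of the acidic 7-hydroxyl under conditions too mild to open the chromone ring; no stereocentre is involved.

Step 5
Reactants: 10 7-(benzyloxy)-4H-chromen-4-one; 11 [3,4-bis(benzyloxy)phenyl]boronic acid
Product: 12 (2S)-7-(benzyloxy)-2-[3,4-bis(benzyloxy)phenyl]-2,3-dihydro-4H-chromen-4-one
Conditions: Pd(OCOCF3)2 (5 mol%), (R)-t-BuPyOx (6 mol%), NH4PF6, H2O, ClCH2CH2Cl, 60 °C
Reagents that add atoms: none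
Why: Asymmetric conjugate addition of an arylboronic acid to the chromone (aryl–Pd insertion into C2=C3, then protonolysis of the Pd enolate): the chiral pyridine–oxazoline ligand selects the enantioface and sets C2 as S, and the base-free medium avoids retro-oxa-Michael opening of the flavanone.

Step 6
Reactants: 8 7-(benzyloxy)-8-bromo-2-[3,4-bis(benzyloxy)phenyl]-4H-chromene; 12 (2S)-7-(benzyloxy)-2-[3,4-bis(benzyloxy)phenyl]-2,3-dihydro-4H-chromen-4-one
Product: 16 (2S)-7-(benzyloxy)-4-{7-(benzyloxy)-2-[3,4-bis(benzyloxy)phenyl]-4H-chromen-8-yl}-2-[3,4-bis(benzyloxy)phenyl]-2H-chromene, via aryllithium 13 (not isolated), via tertiary carbinol 14 (not isolated), via tertiary mesylate 15 (not isolated)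
Conditions: t-BuLi (2.05 equiv), THF, −78 °C; CeCl3, −78 °C; 12; then MsCl, Et3N, −78 → 0 °C; kept from light and acid
Reagents that add atoms: none
Why: Bromine–lithium exchange, transmetalation to the weakly basic organocerium and 1,2-addition to the ketone (which limits enolisation and β-elimination of the ring oxygen), then in situ mesylation and E1 loss of the doubly benzylic tertiary sulfonate towards C3 under basic conditions give the C3=C4 alkene; the C2 centre (S) is not touched and the transient C4 carbinol centre disappears.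

Step 7
Reactants: 16 (2S)-7-(benzyloxy)-4-{7-(benzyloxy)-2-[3,4-bis(benzyloxy)phenyl]-4H-chromen-8-yl}-2-[3,4-bis(benzyloxy)phenyl]-2H-chromene
Product: 19 (2R,3S,4S)-7-(benzyloxy)-4-{(2R,3S)-7-(benzyloxy)-2-[3,4-bis(benzyloxy)phenyl]-3-hydroxychroman-8-yl}-2-[3,4-bis(benzyloxy)phenyl]chroman-3-ol, via monoalkylborane 17 (not isolated), via bis-borane 18 (not isolated)
Conditions: IpcBH2 [from (+)-α-pinene] (1.3 equiv), THF, −25 °C; BH3·SMe2, 0 °C → rt; NaOH, H2O2, 0 °C → rt
Reagents that add atoms: hydrogen peroxide OO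
Why: Sequential hydroboration–oxidation: the bulky IpcBH2 should add cis only to the ring F enol ether, boron at C3' (β to oxygen, remote from the aryl), with reagent-controlled face selection in the sense established for 1-arylcycloalkenes (2'S,3'S, 2,3-trans); the small BH3 then adds to the hindered ring C alkene anti to the C2 aryl with boron at C3 and hydrogen at C4, so cis-addition fixes 3S and 4S (2,3-trans-3,4-trans), and oxidation replaces both C–B bonds with retention.

Step 8
Reactants: 19 (2R,3S,4S)-7-(benzyloxy)-4-{(2R,3S)-7-(benzyloxy)-2-[3,4-bis(benzyloxy)phenyl]-3-hydroxychroman-8-yl}-2-[3,4-bis(benzyloxy)phenyl]chroman-3-ol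
Product: 20 (2R,3S,4S)-2-(3,4-dihydroxyphenyl)-4-[(2R,3S)-2-(3,4-dihydroxyphenyl)-3,7-dihydroxychroman-8-yl]chromane-3,7-diol (fisetinidol-(4α→8)-fisetinidol, CNP0189433.1)
Conditions: H2 (1 atm), Pd(OH)2/C, THF/MeOH, rt
Reagents that add atoms: none
Why: Hydrogenolysis of the six aryl benzyl ethers under neutral conditions at ambient pressure should leave the benzylic C2–O1 bonds, the interflavan bond and all five stereocentres untouched.

Compound list
1 | 1-[3,4-bis(benzyloxy)phenyl]ethan-1-one | CC(=O)c1ccc(OCc2ccccc2)c(OCc2ccccc2)c1 | starting material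
2 | 3-(dimethylamino)-1-[3,4-bis(benzyloxy)phenyl]propan-1-one hydrochloride | C[NH+](C)CCC(=O)c1ccc(OCc2ccccc2)c(OCc2ccccc2)c1.[Cl-] | intermediate
3 | 2-bromobenzene-1,3-diol (2-bromoresorcinol) | Oc1cccc(O)c1Br | starting material
4 | 1-[3,4-bis(benzyloxy)phenyl]prop-2-en-1-one (enone) | C=CC(=O)c1ccc(OCc2ccccc2)c(OCc2ccccc2)c1 | intermediate (not isolated)
5 | 1-[3,4-bis(benzyloxy)phenyl]-3-(3-bromo-2,4-dihydroxyphenyl)propan-1-one (keto-phenol) | O=C(CCc1ccc(O)c(Br)c1O)c1ccc(OCc2ccccc2)c(OCc2ccccc2)c1 | intermediate (not isolated)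
6 | 8-bromo-2-[3,4-bis(benzyloxy)phenyl]chromane-2,7-diol (racemic hemiketal) | OC1(c2ccc(OCc3ccccc3)c(OCc3ccccc3)c2)CCc2ccc(O)c(Br)c2O1 | intermediate (not isolated)
7 | 8-bromo-2-[3,4-bis(benzyloxy)phenyl]-4H-chromen-7-ol | Oc1ccc2CC=C(c3ccc(OCc4ccccc4)c(OCc4ccccc4)c3)Oc2c1Br | intermediate
8 | 7-(benzyloxy)-8-bromo-2-[3,4-bis(benzyloxy)phenyl]-4H-chromene | Brc1c(OCc2ccccc2)ccc2c1OC(c1ccc(OCc3ccccc3)c(OCc3ccccc3)c1)=CC2 | intermediate
9 | 7-hydroxy-4H-chromen-4-one | O=c1ccoc2cc(O)ccc12 | starting material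
10 | 7-(benzyloxy)-4H-chromen-4-one | O=c1ccoc2cc(OCc3ccccc3)ccc12 | intermediate
11 | [3,4-bis(benzyloxy)phenyl]boronic acid | OB(O)c1ccc(OCc2ccccc2)c(OCc2ccccc2)c1 | starting material
12 | (2S)-7-(benzyloxy)-2-[3,4-bis(benzyloxy)phenyl]-2,3-dihydro-4H-chromen-4-one | O=C1C[C@@H](c2ccc(OCc3ccccc3)c(OCc3ccccc3)c2)Oc2cc(OCc3ccccc3)ccc12 | intermediate
13 | {7-(benzyloxy)-2-[3,4-bis(benzyloxy)phenyl]-4H-chromen-8-yl}lithium | [Li]c1c(OCc2ccccc2)ccc2c1OC(c1ccc(OCc3ccccc3)c(OCc3ccccc3)c1)=CC2 | intermediate (not isolated)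
14 | (2S)-7-(benzyloxy)-4-{7-(benzyloxy)-2-[3,4-bis(benzyloxy)phenyl]-4H-chromen-8-yl}-2-[3,4-bis(benzyloxy)phenyl]chroman-4-ol (C4 epimers; present as its cerium alkoxide, drawn as the alcohol) | OC1(c2c(OCc3ccccc3)ccc3c2OC(c2ccc(OCc4ccccc4)c(OCc4ccccc4)c2)=CC3)C[C@@H](c2ccc(OCc3ccccc3)c(OCc3ccccc3)c2)Oc2cc(OCc3ccccc3)ccc12 | intermediate (not isolated)
15 | methanesulfonate of 14 | CS(=O)(=O)OC1(c2c(OCc3ccccc3)ccc3c2OC(c2ccc(OCc4ccccc4)c(OCc4ccccc4)c2)=CC3)C[C@@H](c2ccc(OCc3ccccc3)c(OCc3ccccc3)c2)Oc2cc(OCc3ccccc3)ccc12 | intermediate (not isolated)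
16 | (2S)-7-(benzyloxy)-4-{7-(benzyloxy)-2-[3,4-bis(benzyloxy)phenyl]-4H-chromen-8-yl}-2-[3,4-bis(benzyloxy)phenyl]-2H-chromene | C1(c2c(OCc3ccccc3)ccc3c2OC(c2ccc(OCc4ccccc4)c(OCc4ccccc4)c2)=CC3)=C[C@@H](c2ccc(OCc3ccccc3)c(OCc3ccccc3)c2)Oc2cc(OCc3ccccc3)ccc12 | intermediate
17 | 16 hydroborated at ring F: hydrido(isopinocampheyl)boryl group at C3' (2'S,3'S), ring C alkene intact | C1(c2c(OCc3ccccc3)ccc3c2O[C@H](c2ccc(OCc4ccccc4)c(OCc4ccccc4)c2)[C@@H](B[C@@H]2C[C@@H]4C[C@H]([C@H]2C)C4(C)C)C3)=C[C@@H](c2ccc(OCc3ccccc3)c(OCc3ccccc3)c2)Oc2cc(OCc3ccccc3)ccc12 | intermediate (not isolated)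
18 | bis-borane: 17 with a BH2 group at C3 and hydrogen at C4 (2S,3S,4S) | c1ccccc1COc1ccc2c(c1)O[C@H](c1ccc(OCc3ccccc3)c(OCc3ccccc3)c1)[C@@H](B)[C@@H]2c1c(OCc3ccccc3)ccc2c1O[C@H](c1ccc(OCc3ccccc3)c(OCc3ccccc3)c1)[C@@H](B[C@@H]1C[C@@H]3C[C@H]([C@H]1C)C3(C)C)C2 | intermediate (not isolated)
19 | (2R,3S,4S)-7-(benzyloxy)-4-{(2R,3S)-7-(benzyloxy)-2-[3,4-bis(benzyloxy)phenyl]-3-hydroxychroman-8-yl}-2-[3,4-bis(benzyloxy)phenyl]chroman-3-ol | c1ccccc1COc1ccc2c(c1)O[C@H](c1ccc(OCc3ccccc3)c(OCc3ccccc3)c1)[C@@H](O)[C@@H]2c1c(OCc3ccccc3)ccc2c1O[C@H](c1ccc(OCc3ccccc3)c(OCc3ccccc3)c1)[C@@H](O)C2 | intermediate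
20 | (2R,3S,4S)-2-(3,4-dihydroxyphenyl)-4-[(2R,3S)-2-(3,4-dihydroxyphenyl)-3,7-dihydroxychroman-8-yl]chromane-3,7-diol | Oc1ccc2c(c1)O[C@H](c1ccc(O)c(O)c1)[C@@H](O)[C@@H]2c1c(O)ccc2c1O[C@H](c1ccc(O)c(O)c1)[C@@H](O)C2 | target

Total steps: 8. Longest linear sequence: 6 steps (steps 1, 2, 3, 6, 7, 8).

Steps most likely to fail

Step 2. What may go wrong: acid-promoted disproportionation or oligomerisation of the enol ether as it forms, polymerisation of the vinyl ketone, or a second annulation on the remaining C–H/OH pair. The fallback sets out from 1 and 3 and returns at 7. Ketone 1 is condensed with N,N-dimethylformamide dimethyl acetal (neat, 110 °C) to the (E)-enaminone F1, a β-ketoaldehyde equivalent. Condensation of F1 with 3 in AcOH saturated with HCl at room temperature is the classical benzopyrylium synthesis from a phenol and a 1,3-dielectrophile, and it makes the same two bonds, again in one operation. It should give the 8-bromo-7-hydroxyflavylium chloride F2, an aromatic cation that can neither disproportionate nor be annulated again and that is collected by filtration. Hydride transfer from Hantzsch ester (CH2Cl2, room temperature) to C4 of F2 then gives 7.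

Step 6. What may go wrong: enolisation of 12 by the hindered aryl nucleophile with β-elimination of the ring phenoxide and loss of the C2 configuration, failure of the crowded 1,2-addition, or ionisation at C2 during the elimination. The fallback sets out from 12 and 13 and returns at 16. Ketone 12 is converted under non-basic conditions (Tf2O, 2,6-di-tert-butyl-4-methylpyridine, CH2Cl2, −20 °C) into the enol triflate F3, no enolate being formed. Aryllithium 13 is transmetalated with ZnCl2 to the arylzinc chloride F4. Negishi coupling of F3 with F4 (Pd2(dba)3, SPhos, THF, 50 °C) forms the C4–C8' bond at the alkene oxidation level and gives 16 directly, with neither a carbinol nor a dehydration.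

Step 7. What may go wrong: poor facial discrimination by IpcBH2 at the ring F enol ether next to the bulky C8' substituent, incomplete discrimination between the two alkenes, or β-elimination of the β-aryloxy organoborane before oxidation. The fallback sets out from 8 and returns at 20. The reagent-controlled hydroboration is moved to the fragment: 8 and IpcBH2 [from (+)-α-pinene], then NaOH/H2O2, give through the alkylborane F5 the bromo flavan-3-ol F6, whose enantiomeric purity can be raised by crystallisation. Benzylation (NaH, BnBr, DMF) gives the benzyl ether F7. Treatment with t-BuLi gives the aryllithium F8, which after CeCl3 adds to 12 to give the carbinol F9; MsCl/Et3N converts this through the mesylate F10 into the chromene F11. Only the substrate-controlled hydroboration then remains: BH3·SMe2 and NaOH/H2O2 give through the borane F12 the alcohol F13. Hydrogenolysis as in step 8 removes seven benzyl groups to give 20.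

Further compounds
F1 | step 2 | (2E)-3-(dimethylamino)-1-[3,4-bis(benzyloxy)phenyl]prop-2-en-1-one | CN(C)/C=C/C(=O)c1ccc(OCc2ccccc2)c(OCc2ccccc2)c1
F2 | step 2 | 8-bromo-7-hydroxy-2-[3,4-bis(benzyloxy)phenyl]chromenylium chloride | Oc1ccc2ccc(-c3ccc(OCc4ccccc4)c(OCc4ccccc4)c3)[o+]c2c1Br.[Cl-]
F3 | step 6 | (2S)-7-(benzyloxy)-2-[3,4-bis(benzyloxy)phenyl]-2H-chromen-4-yl trifluoromethanesulfonate | FC(F)(F)S(=O)(=O)OC1=C[C@@H](c2ccc(OCc3ccccc3)c(OCc3ccccc3)c2)Oc2cc(OCc3ccccc3)ccc12
F4 | step 6 | {7-(benzyloxy)-2-[3,4-bis(benzyloxy)phenyl]-4H-chromen-8-yl}zinc chloride | Cl[Zn]c1c(OCc2ccccc2)ccc2c1OC(c1ccc(OCc3ccccc3)c(OCc3ccccc3)c1)=CC2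
F5 | step 7 | (2S,3S)-7-(benzyloxy)-2-[3,4-bis(benzyloxy)phenyl]-8-bromo-3-[hydrido(isopinocampheyl)boryl]chromane | Brc1c(OCc3ccccc3)ccc2c1O[C@H](c1ccc(OCc3ccccc3)c(OCc3ccccc3)c1)[C@@H](B[C@@H]1C[C@@H]3C[C@H]([C@H]1C)C3(C)C)C2
F6 | step 7 | (2R,3S)-7-(benzyloxy)-2-[3,4-bis(benzyloxy)phenyl]-8-bromochroman-3-ol | Brc1c(OCc3ccccc3)ccc2c1O[C@H](c1ccc(OCc3ccccc3)c(OCc3ccccc3)c1)[C@@H](O)C2
F7 | step 7 | (2R,3S)-3,7-bis(benzyloxy)-2-[3,4-bis(benzyloxy)phenyl]-8-bromochromane | Brc1c(OCc3ccccc3)ccc2c1O[C@H](c1ccc(OCc3ccccc3)c(OCc3ccccc3)c1)[C@@H](OCc1ccccc1)C2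
F8 | step 7 | {(2R,3S)-3,7-bis(benzyloxy)-2-[3,4-bis(benzyloxy)phenyl]chroman-8-yl}lithium | [Li]c1c(OCc3ccccc3)ccc2c1O[C@H](c1ccc(OCc3ccccc3)c(OCc3ccccc3)c1)[C@@H](OCc1ccccc1)C2
F9 | step 7 | (2S)-7-(benzyloxy)-4-{(2R,3S)-3,7-bis(benzyloxy)-2-[3,4-bis(benzyloxy)phenyl]chroman-8-yl}-2-[3,4-bis(benzyloxy)phenyl]chroman-4-ol (C4 epimers) | OC1(c2c(OCc3ccccc3)ccc3c2O[C@H](c2ccc(OCc4ccccc4)c(OCc4ccccc4)c2)[C@@H](OCc2ccccc2)C3)C[C@@H](c2ccc(OCc3ccccc3)c(OCc3ccccc3)c2)Oc2cc(OCc3ccccc3)ccc12
F10 | step 7 | methanesulfonate of F9 | CS(=O)(=O)OC1(c2c(OCc3ccccc3)ccc3c2O[C@H](c2ccc(OCc4ccccc4)c(OCc4ccccc4)c2)[C@@H](OCc2ccccc2)C3)C[C@@H](c2ccc(OCc3ccccc3)c(OCc3ccccc3)c2)Oc2cc(OCc3ccccc3)ccc12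
F11 | step 7 | (2S)-7-(benzyloxy)-4-{(2R,3S)-3,7-bis(benzyloxy)-2-[3,4-bis(benzyloxy)phenyl]chroman-8-yl}-2-[3,4-bis(benzyloxy)phenyl]-2H-chromene | C1(c2c(OCc3ccccc3)ccc3c2O[C@H](c2ccc(OCc4ccccc4)c(OCc4ccccc4)c2)[C@@H](OCc2ccccc2)C3)=C[C@@H](c2ccc(OCc3ccccc3)c(OCc3ccccc3)c2)Oc2cc(OCc3ccccc3)ccc12
F12 | step 7 | (2S,3S,4S)-3-boranyl adduct of F11 (BH2 at C3, hydrogen at C4) | c1ccccc1COc1ccc2c(c1)O[C@H](c1ccc(OCc3ccccc3)c(OCc3ccccc3)c1)[C@@H](B)[C@@H]2c1c(OCc3ccccc3)ccc2c1O[C@H](c1ccc(OCc3ccccc3)c(OCc3ccccc3)c1)[C@@H](OCc1ccccc1)C2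
F13 | step 7 | (2R,3S,4S)-7-(benzyloxy)-4-{(2R,3S)-3,7-bis(benzyloxy)-2-[3,4-bis(benzyloxy)phenyl]chroman-8-yl}-2-[3,4-bis(benzyloxy)phenyl]chroman-3-ol | c1ccccc1COc1ccc2c(c1)O[C@H](c1ccc(OCc3ccccc3)c(OCc3ccccc3)c1)[C@@H](O)[C@@H]2c1c(OCc3ccccc3)ccc2c1O[C@H](c1ccc(OCc3ccccc3)c(OCc3ccccc3)c1)[C@@H](OCc1ccccc1)C2
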